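The symmetrical 3,3'-biindole is made by growing its second indole onto a ready-made 5-bromoindole. The benzo ring of the new unit (C3a, C4, C5, C6, C7, C7a; Br on C5, N1 on C7a) is cut at C3a–C7a and C6–C7 into a 2-bromo-1-en-3-yne and an N-ethynyl carbamate held together by N1–C2–C3. One thermal intramolecular [4+2] cycloaddition then closes the benzene ring and the five-membered nitrogen ring together, with the C5 bromine already in place. The precursor is a methyl N-ethynylcarbamate whose N–CH2–CH(5-bromo-1-tosylindol-3-yl) tether ends in the bromoenyne; aromatisation, N-deprotection and twofold C2 bromination finish the target.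

Key step: step 9

Remark: the ynamide terminus is carried as its triisopropylsilyl derivative until the bromoenyne has been installed, because a free N-ethynyl group would itself couple under Sonogashira conditions; the C-alkyne carries a trimethylsilyl group so that the two can be told apart.

Remark: the indoline C3 stereocentre is carried as the racemate and disappears on aromatisation; the target is achiral, so no stereocontrol is planned.

Step 1
Reactants: 1 5-bromoindole-3-carbaldehyde
Product: 2 5-bromo-1-tosylindole-3-carbaldehyde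
Conditions: TsCl, Et3N, DMAP (cat.), CH2Cl2, 0 °C to rt
Reagents that add atoms: p-toluenesulfonyl chloride, Cc1ccc(cc1)S(Cl)(=O)=O
Why: N-sulfonylation of the acidic indole N–H under DMAP catalysis is routine, and the tosyl group makes the later nitroalkene a true Michael acceptor and protects N1 against the bases used afterwards.

Step 2
Reactants: 2 5-bromo-1-tosylindole-3-carbaldehyde; 3 nitromethane
Product: 4 (E)-5-bromo-3-(2-nitrovinyl)-1-tosylindole
Conditions: MeNO2 (solvent), NH4OAc (0.5 equiv), 100 °C
Reagents that add atoms: none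
Why: Henry (nitroaldol) condensation with dehydration in the same pot should give the conjugated nitroalkene as the thermodynamically favoured E isomer.

Step 3
Reactants: 4 (E)-5-bromo-3-(2-nitrovinyl)-1-tosylindole; 5 trimethylsilylacetylene
Product: 8 racemic 5-bromo-3-[1-nitro-4-(trimethylsilyl)but-3-yn-2-yl]-1-tosylindole, via lithium trimethylsilylacetylide 6 (not isolated), via lithium nitronate 7 (not isolated)
Conditions: 5 (1.5 equiv), n-BuLi, THF, –78 °C; then 4 added slowly, –78 °C; AcOH, –78 °C to rt
Reagents that add atoms: none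
Why: Michael addition of an organolithium to a nitroalkene: slow addition of 4 to excess acetylide at –78 °C keeps nitronate 7 from adding to unreacted nitroalkene, cold protonation gives the nitroalkane, and the new stereocentre forms without control as the racemate.

Step 4
Reactants: 8 racemic 5-bromo-3-[1-nitro-4-(trimethylsilyl)but-3-yn-2-yl]-1-tosylindole
Product: 10 racemic methyl N-[2-(5-bromo-1-tosylindol-3-yl)-4-(trimethylsilyl)but-3-yn-1-yl]carbamate, via primary amine 9 (not isolated)
Conditions: Zn dust, aq HCl, MeOH/THF, 0 °C to rt; filter; then NaHCO3, ClCO2Me, CH2Cl2/H2O, 0 °C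
Reagents that add atoms: methyl chloroformate, COC(Cl)=O
Why: Dissolving-metal reduction of a primary aliphatic nitro group with Zn and acid spares the aryl bromide, the sulfonamide and the silylalkyne, and Schotten–Baumann acylation of the crude amine gives the carbamate.

Step 5
Reactants: 10 racemic methyl N-[2-(5-bromo-1-tosylindol-3-yl)-4-(trimethylsilyl)but-3-yn-1-yl]carbamate; 11 (bromoethynyl)triisopropylsilane
Product: 14 racemic methyl N-[2-(5-bromo-1-tosylindol-3-yl)-4-(trimethylsilyl)but-3-yn-1-yl]-N-[(triisopropylsilyl)ethynyl]carbamate, via potassium carbamate salt 12 (not isolated), via copper amide 13 (not isolated)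
Conditions: KN(SiMe3)2 (1.0 equiv), THF/pyridine, 0 °C; CuI (1.0 equiv), rt; then 11 (2 equiv, slow addition), rt
Reagents that add atoms: none
Why: Copper-mediated N-alkynylation of an acyclic carbamate with a 1-bromoalkyne (Ullmann-type amidation at an sp carbon): one equivalent of base removes only the carbamate N–H, and the copper amide couples with the hindered bromoalkyne at room temperature.

Step 6
Reactants: 14 racemic methyl N-[2-(5-bromo-1-tosylindol-3-yl)-4-(trimethylsilyl)but-3-yn-1-yl]-N-[(triisopropylsilyl)ethynyl]carbamate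
Product: 15 racemic methyl N-[2-(5-bromo-1-tosylindol-3-yl)but-3-yn-1-yl]-N-[(triisopropylsilyl)ethynyl]carbamate
Conditions: K2CO3 (0.2 equiv), MeOH/THF, 0 °C
Reagents that add atoms: none
Why: Methoxide-catalysed protodesilylation removes the small trimethylsilyl group from the C-alkyne, while the bulky triisopropylsilyl group on the ynamide, the carbamate and the N-tosyl group should survive catalytic base at 0 °C.

Step 7
Reactants: 15 racemic methyl N-[2-(5-bromo-1-tosylindol-3-yl)but-3-yn-1-yl]-N-[(triisopropylsilyl)ethynyl]carbamate; 16 1,1-dibromoethene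
Product: 17 racemic methyl N-[5-bromo-2-(5-bromo-1-tosylindol-3-yl)hex-5-en-3-yn-1-yl]-N-[(triisopropylsilyl)ethynyl]carbamate
Conditions: 16 (5 equiv), Pd(PPh3)4 (5 mol %), CuI (10 mol %), i-Pr2NH, THF, 0 °C to rt
Reagents that add atoms: none
Why: Sonogashira coupling: the geminal dibromoalkene adds oxidatively to zerovalent palladium at room temperature far faster than the two aryl bromides, and the excess of dihalide should hold the reaction at monocoupling to give the 2-bromo-1-en-3-yne.

Step 8
Reactants: 17 racemic methyl N-[5-bromo-2-(5-bromo-1-tosylindol-3-yl)hex-5-en-3-yn-1-yl]-N-[(triisopropylsilyl)ethynyl]carbamate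
Product: 18 racemic methyl N-[5-bromo-2-(5-bromo-1-tosylindol-3-yl)hex-5-en-3-yn-1-yl]-N-ethynylcarbamate
Conditions: Bu4NF (1.1 equiv), AcOH (1.1 equiv), THF, –40 to 0 °C
Reagents that add atoms: none
Why: Fluoride-induced protodesilylation of a silyl ynamide is fast at low temperature, and the acetic acid buffer should prevent loss of HBr from the bromoalkene and base-induced isomerisation at the propargylic C–H.

Step 9
Reactants: 18 racemic methyl N-[5-bromo-2-(5-bromo-1-tosylindol-3-yl)hex-5-en-3-yn-1-yl]-N-ethynylcarbamate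
Product: 20 racemic methyl 5-bromo-3-(5-bromo-1-tosylindol-3-yl)indoline-1-carboxylate, via cyclic allene 19 (not isolated)
Conditions: BHT (1 equiv), degassed toluene (0.02 M), sealed tube, 150–180 °C
Reagents that add atoms: none
Why: On heating, the 2-bromo-1-en-3-yne (C3a≡C4–C5(Br)=C6) acts as the four-carbon partner and the ynamide triple bond (C7≡C7a) as the two-carbon partner of an intramolecular [4+2] cycloaddition that forms C3a–C7a and C6–C7 and gives the strained isoaromatic cyclic allene 19, which aromatises by shift of one C6 hydrogen to C4. The closest known reaction type is the thermal intramolecular enyne–ynamide (dehydro-Diels–Alder) benzannulation that gives N-acylindolines from carbamate-tethered substrates of this kind. The five-membered ring N1–C2–C3–C3a–C7a closes through the C3a–C7a bond, exo with respect to both triple bonds as the three-atom tether dictates, and the six-membered carbocycle closes through C6–C7 as the second bond of the same cycloaddition. No stereocentre is created; the existing C3 centre stays racemic and is removed in step 10. The step needs the [4+2] mode to win over intermolecular oligomerisation and needs the correct regiochemistry: high dilution and the radical inhibitor favour the intramolecular path, the tether fixes the ring fusion, and the bromine on the internal alkene carbon can only end up on C5 while the hydrogen of the terminal ynamide ends up on C7.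

Step 10
Reactants: 20 racemic methyl 5-bromo-3-(5-bromo-1-tosylindol-3-yl)indoline-1-carboxylate
Product: 21 methyl 5-bromo-3-(5-bromo-1-tosylindol-3-yl)indole-1-carboxylate
Conditions: o-chloranil (1.5 equiv), toluene, 80 °C
Reagents that add atoms: none
Why: Quinone dehydrogenation: hydride abstraction from the doubly benzylic C3–H followed by loss of a C2 proton aromatises the N-acylindoline to the N-acylindole and removes the only stereocentre, while the sulfonylated indole and the aryl bromides are inert to the quinone.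

Step 11
Reactants: 21 methyl 5-bromo-3-(5-bromo-1-tosylindol-3-yl)indole-1-carboxylate
Product: 22 5,5'-dibromo-1H,1'H-3,3'-biindole
Conditions: Cs2CO3 (3 equiv), THF/MeOH 2:1, 65 °C, under argon
Reagents that add atoms: none
Why: Methanolysis with Cs2CO3: on an indole nitrogen both the methoxycarbonyl and the tosyl group are activated, because the indolide is a good leaving group, so methoxide should cleave both in one operation without touching the aryl bromides.

Step 12
Reactants: 22 5,5'-dibromo-1H,1'H-3,3'-biindole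
Product: 23 Rivularin-c (2,2',5,5'-tetrabromo-1H,1'H-3,3'-biindole)
Conditions: NBS (2.05 equiv), dry THF, –78 to 0 °C, dark
Reagents that add atoms: N-bromosuccinimide, O=C1CCC(=O)N1Br
Why: Electrophilic bromination with NBS: a 3-substituted indole is attacked at C3 and the bromine reaches C2 after 1,2-shift and tautomerisation, C2 being the only free pyrrole position of each half and the benzo rings being deactivated by the C5 and C5' bromines, so two equivalents should give the 2,2'-dibromide.

Compound list
1 | 5-bromoindole-3-carbaldehyde | O=Cc1c[nH]c2ccc(Br)cc12 | starting material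
2 | 5-bromo-1-tosylindole-3-carbaldehyde | O=Cc1cn(S(=O)(=O)c2ccc(C)cc2)c2ccc(Br)cc12 | intermediate
3 | nitromethane | C[N+](=O)[O-] | starting material
4 | (E)-5-bromo-3-(2-nitrovinyl)-1-tosylindole | O=[N+]([O-])/C=C/c1cn(S(=O)(=O)c2ccc(C)cc2)c2ccc(Br)cc12 | intermediate
5 | trimethylsilylacetylene | C#C[Si](C)(C)C | starting material
6 | lithium trimethylsilylacetylide (not isolated) | [Li]C#C[Si](C)(C)C | intermediate
7 | lithium nitronate of 8, racemic (not isolated) | [Li+].[O-][N+]([O-])=CC(C#C[Si](C)(C)C)c1cn(S(=O)(=O)c2ccc(C)cc2)c2ccc(Br)cc12 | intermediate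
8 | racemic 5-bromo-3-[1-nitro-4-(trimethylsilyl)but-3-yn-2-yl]-1-tosylindole | O=[N+]([O-])CC(C#C[Si](C)(C)C)c1cn(S(=O)(=O)c2ccc(C)cc2)c2ccc(Br)cc12 | intermediate
9 | racemic 2-(5-bromo-1-tosylindol-3-yl)-4-(trimethylsilyl)but-3-yn-1-amine (not isolated) | NCC(C#C[Si](C)(C)C)c1cn(S(=O)(=O)c2ccc(C)cc2)c2ccc(Br)cc12 | intermediate
10 | racemic methyl N-[2-(5-bromo-1-tosylindol-3-yl)-4-(trimethylsilyl)but-3-yn-1-yl]carbamate | COC(=O)NCC(C#C[Si](C)(C)C)c1cn(S(=O)(=O)c2ccc(C)cc2)c2ccc(Br)cc12 | intermediate
11 | (bromoethynyl)triisopropylsilane | BrC#C[Si](C(C)C)(C(C)C)C(C)C | starting material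
12 | potassium salt of carbamate 10, racemic (not isolated) | [K+].COC(=O)[N-]CC(C#C[Si](C)(C)C)c1cn(S(=O)(=O)c2ccc(C)cc2)c2ccc(Br)cc12 | intermediate
13 | copper amide of carbamate 10, racemic (not isolated) | COC(=O)N([Cu])CC(C#C[Si](C)(C)C)c1cn(S(=O)(=O)c2ccc(C)cc2)c2ccc(Br)cc12 | intermediate
14 | racemic methyl N-[2-(5-bromo-1-tosylindol-3-yl)-4-(trimethylsilyl)but-3-yn-1-yl]-N-[(triisopropylsilyl)ethynyl]carbamate | COC(=O)N(C#C[Si](C(C)C)(C(C)C)C(C)C)CC(C#C[Si](C)(C)C)c1cn(S(=O)(=O)c2ccc(C)cc2)c2ccc(Br)cc12 | intermediate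
15 | racemic methyl N-[2-(5-bromo-1-tosylindol-3-yl)but-3-yn-1-yl]-N-[(triisopropylsilyl)ethynyl]carbamate | COC(=O)N(C#C[Si](C(C)C)(C(C)C)C(C)C)CC(C#C)c1cn(S(=O)(=O)c2ccc(C)cc2)c2ccc(Br)cc12 | intermediate
16 | 1,1-dibromoethene | C=C(Br)Br | starting material
17 | racemic methyl N-[5-bromo-2-(5-bromo-1-tosylindol-3-yl)hex-5-en-3-yn-1-yl]-N-[(triisopropylsilyl)ethynyl]carbamate | COC(=O)N(C#C[Si](C(C)C)(C(C)C)C(C)C)CC(C#CC(Br)=C)c1cn(S(=O)(=O)c2ccc(C)cc2)c2ccc(Br)cc12 | intermediate
18 | racemic methyl N-[5-bromo-2-(5-bromo-1-tosylindol-3-yl)hex-5-en-3-yn-1-yl]-N-ethynylcarbamate | COC(=O)N(C#C)CC(C#CC(Br)=C)c1cn(S(=O)(=O)c2ccc(C)cc2)c2ccc(Br)cc12 | intermediate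
19 | cyclic allene, racemic: methyl 5-bromo-3-(5-bromo-1-tosylindol-3-yl)-2,3-dihydro-6H-indole-1-carboxylate with cumulated C3a=C4=C5 and C7=C7a double bonds (not isolated) | COC(=O)N1CC(c2cn(S(=O)(=O)c3ccc(C)cc3)c3ccc(Br)cc23)C2=C=C(Br)CC=C12 | intermediate
20 | racemic methyl 5-bromo-3-(5-bromo-1-tosylindol-3-yl)indoline-1-carboxylate | COC(=O)N1CC(c2cn(S(=O)(=O)c3ccc(C)cc3)c3ccc(Br)cc23)c2cc(Br)ccc21 | intermediate
21 | methyl 5-bromo-3-(5-bromo-1-tosylindol-3-yl)indole-1-carboxylate | COC(=O)n1cc(-c2cn(S(=O)(=O)c3ccc(C)cc3)c3ccc(Br)cc23)c2cc(Br)ccc21 | intermediate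
22 | 5,5'-dibromo-1H,1'H-3,3'-biindole | Brc1ccc2[nH]cc(-c3c[nH]c4ccc(Br)cc34)c2c1 | intermediate
23 | Rivularin-c, 2,2',5,5'-tetrabromo-1H,1'H-3,3'-biindole (achiral) | Brc1ccc2[nH]c(Br)c(-c3c(Br)[nH]c4ccc(Br)cc34)c2c1 | target

Total step count: 12. Longest linear sequence: 12 steps, from 1 to 23.

Steps most likely to fail

1. Step 9. Thermal oligomerisation of the bromoenyne, or loss of HBr from it, may outrun the cycloaddition, or the cyclic allene may be diverted before the hydrogen shift. The fallback sets out from 2 and returns at 22. Wittig methoxymethylenation of 2 with Ph3P=CHOMe (from (methoxymethyl)triphenylphosphonium chloride and KOt-Bu, THF, 0 °C) should give the enol ether 5-bromo-3-(2-methoxyvinyl)-1-tosylindole F1 as an E/Z mixture. Heating F1 with 4-bromophenylhydrazine hydrochloride in aqueous H2SO4/EtOH should unmask the aldehyde and form 2-(5-bromo-1-tosylindol-3-yl)acetaldehyde 4-bromophenylhydrazone F2 (not isolated). Fischer indolisation of this hydrazone in the same pot should give 5-bromo-3-(5-bromo-1-tosylindol-3-yl)-1H-indole F3. Cs2CO3 in THF/MeOH at 65 °C then removes the tosyl group and gives 22.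

2. Step 7. A second coupling at the remaining vinylic bromide, polymerisation of the dihalide, or competing insertion into an aryl C–Br bond may erode the monocoupling. The fallback sets out from 15 and returns at 20. Sonogashira coupling of 15 with (1-bromovinyl)trimethylsilane (Pd(PPh3)4, CuI, i-Pr2NH, THF, rt), a monobromide that cannot couple twice, should give racemic methyl N-[2-(5-bromo-1-tosylindol-3-yl)-5-(trimethylsilyl)hex-5-en-3-yn-1-yl]-N-[(triisopropylsilyl)ethynyl]carbamate F4. Buffered Bu4NF/AcOH at low temperature should give racemic methyl N-[2-(5-bromo-1-tosylindol-3-yl)-5-(trimethylsilyl)hex-5-en-3-yn-1-yl]-N-ethynylcarbamate F5. Heating as in step 9 should give racemic methyl 3-(5-bromo-1-tosylindol-3-yl)-5-(trimethylsilyl)indoline-1-carboxylate F6. Ipso-bromodesilylation with Br2 in CH2Cl2 at –78 °C, at the position para to the carbamate nitrogen, then gives 20.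

3. Step 12. Over-oxidation of the electron-rich free biindole, bromination on a benzo ring, or hydrolysis of a 3-bromoindolenine to an oxindole may compete with clean C2 bromination. The fallback sets out from 22 and returns at 23. Boc2O with DMAP in MeCN should give di-tert-butyl 5,5'-dibromo-3,3'-biindole-1,1'-dicarboxylate F7. Carbamate-directed deprotonation at C2 and C2' with LiN(i-Pr)2 in THF at –78 °C, a base that does not exchange with the aryl bromides, should give di-tert-butyl 5,5'-dibromo-2,2'-dilithio-3,3'-biindole-1,1'-dicarboxylate F8 (not isolated). Quenching with 1,2-dibromotetrachloroethane should give di-tert-butyl 2,2',5,5'-tetrabromo-3,3'-biindole-1,1'-dicarboxylate F9. CF3CO2H in CH2Cl2 then removes both Boc groups and gives 23.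

Further compounds
F1 | step 9 | 5-bromo-3-(2-methoxyvinyl)-1-tosylindole (E/Z mixture) | COC=Cc1cn(S(=O)(=O)c2ccc(C)cc2)c2ccc(Br)cc12
F2 | step 9 | 2-(5-bromo-1-tosylindol-3-yl)acetaldehyde 4-bromophenylhydrazone | Brc1ccc(NN=CCc2cn(S(=O)(=O)c3ccc(C)cc3)c3ccc(Br)cc23)cc1
F3 | step 9 | 5-bromo-3-(5-bromo-1-tosylindol-3-yl)-1H-indole | Cc1ccc(cc1)S(=O)(=O)n1cc(-c2c[nH]c3ccc(Br)cc23)c2cc(Br)ccc21
F4 | step 7 | racemic methyl N-[2-(5-bromo-1-tosylindol-3-yl)-5-(trimethylsilyl)hex-5-en-3-yn-1-yl]-N-[(triisopropylsilyl)ethynyl]carbamate | COC(=O)N(C#C[Si](C(C)C)(C(C)C)C(C)C)CC(C#CC(=C)[Si](C)(C)C)c1cn(S(=O)(=O)c2ccc(C)cc2)c2ccc(Br)cc12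
F5 | step 7 | racemic methyl N-[2-(5-bromo-1-tosylindol-3-yl)-5-(trimethylsilyl)hex-5-en-3-yn-1-yl]-N-ethynylcarbamate | COC(=O)N(C#C)CC(C#CC(=C)[Si](C)(C)C)c1cn(S(=O)(=O)c2ccc(C)cc2)c2ccc(Br)cc12
F6 | step 7 | racemic methyl 3-(5-bromo-1-tosylindol-3-yl)-5-(trimethylsilyl)indoline-1-carboxylate | COC(=O)N1CC(c2cn(S(=O)(=O)c3ccc(C)cc3)c3ccc(Br)cc23)c2cc([Si](C)(C)C)ccc21
F7 | step 12 | di-tert-butyl 5,5'-dibromo-3,3'-biindole-1,1'-dicarboxylate | CC(C)(C)OC(=O)n1cc(-c2cn(C(=O)OC(C)(C)C)c3ccc(Br)cc23)c2cc(Br)ccc21
F8 | step 12 | di-tert-butyl 5,5'-dibromo-2,2'-dilithio-3,3'-biindole-1,1'-dicarboxylate | CC(C)(C)OC(=O)n1c([Li])c(-c2c([Li])n(C(=O)OC(C)(C)C)c3ccc(Br)cc23)c2cc(Br)ccc21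
F9 | step 12 | di-tert-butyl 2,2',5,5'-tetrabromo-3,3'-biindole-1,1'-dicarboxylate | CC(C)(C)OC(=O)n1c(Br)c(-c2c(Br)n(C(=O)OC(C)(C)C)c3ccc(Br)cc23)c2cc(Br)ccc21
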